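Readings and results were computed from invented constants; the scatter is artificial.

Not full conversion. The hunch that elm turns its whole charge into E runs against the balance of X in the runs so far.

| flask | X | E | time |
|---|---|---|---|
| alder | 0.200 M |  |  |
| birch | 0.0800 M |  |  |
| maple | 0.200 M | 0.100 M |  |
| cedar | 0.300 M |  |  |
| elm | 0.410 M |  | 28 min |

| alder run: time / min | alder run: [E] / M | birch run: time / min | birch run: [E] / M | maple run: time / min | maple run: [E] / M | cedar run: time / min | cedar run: [E] / M |
|---|---|---|---|---|---|---|---|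
| 1.1 | 7 × 10⁻⁴ | 1.1 | 0 | 1.1 | 0.1702 | 1.1 | 0.0014 |
| 1.9 | 0.0022 | 1.9 | 0 | 1.9 | 0.2097 | 1.9 | 0.0023 |
| 3.3 | 0.0033 | 3.3 | 3 × 10⁻⁴ | 3.3 | 0.2478 | 3.3 | 0.0069 |
| 5.6 | 0.0082 | 5.6 | 0.0018 | 5.6 | 0.2653 | 5.6 | 0.0202 |
| 9.6 | 0.0253 | 9.6 | 0.0044 | 9.6 | 0.2686 | 9.6 | 0.0564 |
| 16 | 0.0543 | 16 | 0.0107 | 16 | 0.2688 | 16 | 0.0925 |
| 28 | 0.0729 | 28 | 0.0237 | 28 | 0.2697 | 28 | 0.1003 |

(standard deviation of a reading: 6 × 10⁻⁴ M)

- the exponent of [X] in the starting rate at the charge of the alder run (at the point where two percent of the X have become E) (one fixed amount of E, the same in the runs compared)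
- E in the elm run at 28 min, as a share of the X charged

- Overall: X -> E.
- Constant volume, constant temperature.
- An order is taken over about fifteen percent of the charge, up and down.

At 28 min the alder run holds 0.0729 M of E from 0.200 M of X, so 63.5% of the charge is not there as E. That share, X charged minus E made, over X charged, is the missing share, the complement of the yield.

| Run | E made by 28 min | Missing share |
|---|---|---|
| alder | 0.0729 M | 63.5% |
| cedar | 0.1003 M | 66.6% |
| maple | 0.170 M | 15.2% |

Cedar, with the larger charge, misses more than alder. Maple, with alder's charge plus a seed of E, misses less than alder. These readings suggest a second road for X that competes with the road to E. A straight line through alder and cedar, carried to the 0.410 M of elm, gives a missing share of 69.9%, so this reckoning puts E at 30.1% of the charge.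

The forecast gives an exponent of 1.1 and a share of 30.5%, above the 30.1% of this reckoning: “Extrapolating, elm should have stalled by 28 min at about 30%”.

The flask gives an exponent of 1.0 at the charge of the alder run and a share of 31.6% in the elm run at 28 min.

    2 X ⇌ G + X (2.100 M⁻¹ min⁻¹, 30.12 M⁻¹ min⁻¹)
    G → E (0.04668 min⁻¹)
    2 X → Qa (0.5082 M⁻¹ min⁻¹)
    X + E → 2 E (3.420 M⁻¹ min⁻¹)

The missing share of the elm run is therefore 68.4%, larger than the 63.5% of alder. With the loss of X in pairs to Qa taken away, the elm run reaches 99.8% instead of 31.6%, so that loss is the main reason for the missing share, worth 68 percentage points.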